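**Retrosynthetic overview**

1. Germacrane locants are used: ring A is the carbocycle C1–C10, ring B the lactone O6–C6–C7–C11–C12 (C13 exocyclic methylene), C14 the carboxyl carbon on C10, C15 the methyl on C4. The C14 acid (carried as a 2-(trimethylsilyl)ethyl ester), the C9 acetate and the C8 epoxyangelate (acid 21, fragment C) are adjusted last.
2. Key disconnection C6–C7. The enabling feature is the α-methylene-γ-lactone ring B fused to ring A at C6–C7: the carbinol carbon C6 is bonded to C7, the γ-carbon of the allyl unit C13=C11(C12)–C7. A CrCl2-mediated intramolecular carbonyl allylation (Nozaki–Hiyama–Kishi type) of seco-aldehyde 32 closes ring A and, by lactonisation in the same flask, ring B; the ring-cis C1=C10 alkene and the two cis-oxiranes (C2–C3, C4–C5) bend the chain so that C6 and C7 meet.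
3. Seco chain 32: C11–C13 by a Morita–Baylis–Hillman reaction at a C7 aldehyde followed by SN2′ bromination; C1=C10 by ester enolate aldol addition and dehydration between fragment B and fragment A.
4. Fragment A (C1–C6, C15): both oxiranes by two Sharpless epoxidations from (Z)-3-methylpent-2-en-4-yn-1-ol. Fragment B (C7–C10, C14): chelation-controlled Mukaiyama aldol on an aldehyde from (S)-but-3-ene-1,2-diol. Fragment C: Sharpless epoxidation of angelyl alcohol.
5. Order of ring formation: oxirane C4–C5, oxirane C2–C3, then ring A and ring B together in the key step; the oxirane of the C8 acyl group is made separately and attached afterwards.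

Key step: step 23

Remark (assumption): 1, 9, 13, 18 and 28 are taken as purchasable single isomers; germacrane locants are also used for open-chain intermediates, and CIP descriptors are given in the compound list.

**Route**

Step 1
Reactants: 1 (2Z)-3-methylpent-2-en-4-yn-1-ol
Product: 2 [(2R,3S)-3-ethynyl-3-methyloxiran-2-yl]methanol
Conditions: Ti(OiPr)4 (0.1 equiv), D-(−)-diethyl tartrate (0.12 equiv), t-BuOOH, 4 Å molecular sieves, CH2Cl2, −20 °C
Reagents that add atoms: tert-butyl hydroperoxide CC(C)(C)OO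
Why: Katsuki–Sharpless asymmetric epoxidation of a (Z)-trisubstituted primary allylic alcohol: the titanium D-tartrate complex should deliver oxygen to the face that makes the carbinol-bearing oxirane carbon (C5) R, the Z geometry then fixes C4 in a cis-oxirane, and the alkyne is inert.

Step 2
Reactants: 2 [(2R,3S)-3-ethynyl-3-methyloxiran-2-yl]methanol
Product: 3 (2S,3R)-3-{[(3,4-dimethoxybenzyl)oxy]methyl}-2-ethynyl-2-methyloxirane
Conditions: NaH, 3,4-dimethoxybenzyl bromide, n-Bu4NI (cat.), THF, 0 °C to rt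
Reagents that add atoms: 3,4-dimethoxybenzyl bromide COc1ccc(CBr)cc1OC
Why: Williamson etherification of the primary alkoxide (SN2 at the benzylic bromide); this ether is chosen because DDQ cleaves it faster than the naphthylmethyl ether used at C8, and no stereocentre is touched.

Step 3
Reactants: 3 (2S,3R)-3-{[(3,4-dimethoxybenzyl)oxy]methyl}-2-ethynyl-2-methyloxirane
Product: 5 propargylic alcohol 3-[(2S,3R)-3-{[(3,4-dimethoxybenzyl)oxy]methyl}-2-methyloxiran-2-yl]prop-2-yn-1-ol, via lithium acetylide 4 (not isolated)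
Conditions: n-BuLi, THF, −78 °C; (CH2O)n, −78 °C to rt; H2O
Reagents that add atoms: formaldehyde (as paraformaldehyde) C=O
Why: Deprotonation of the terminal alkyne and 1,2-addition of the lithium acetylide to formaldehyde (alkynylation) add C1 as a propargylic alcohol; at −78 °C the oxirane is not attacked.

Step 4
Reactants: 5 propargylic alcohol
Product: 6 (2Z)-3-[(2S,3R)-3-{[(3,4-dimethoxybenzyl)oxy]methyl}-2-methyloxiran-2-yl]prop-2-en-1-ol
Conditions: H2 (1 atm), Pd on CaCO3 poisoned with Pb(OAc)2, quinoline, EtOAc, rt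
Reagents that add atoms: none
Why: Lindlar semi-hydrogenation adds H2 syn to the alkyne and stops at the alkene, which sets the cis C2=C3 geometry needed for the cis-oxirane; benzylic ether and oxirane should not be hydrogenolysed on the poisoned catalyst.

Step 5
Reactants: 6 cis-allylic alcohol
Product: 7 {(2R,3R)-3-[(2R,3R)-3-{[(3,4-dimethoxybenzyl)oxy]methyl}-2-methyloxiran-2-yl]oxiran-2-yl}methanol
Conditions: Ti(OiPr)4 (0.3 equiv), D-(−)-diethyl tartrate (0.36 equiv), t-BuOOH, 4 Å molecular sieves, CH2Cl2, −20 °C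
Reagents that add atoms: tert-butyl hydroperoxide CC(C)(C)OO
Why: Second Katsuki–Sharpless asymmetric epoxidation, now directed by the C1 hydroxyl: the D-tartrate complex should again make the carbinol-bearing oxirane carbon (C2) R and the cis geometry then gives 3R, i.e. reagent control over the existing oxirane.

Step 6
Reactants: 7 bis-epoxy alcohol
Product: 8 (2S,3R)-3-[(2R,3R)-3-{[(3,4-dimethoxybenzyl)oxy]methyl}-2-methyloxiran-2-yl]oxirane-2-carbaldehyde (fragment A)
Conditions: TEMPO (0.1 equiv), PhI(OAc)2, CH2Cl2, rt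
Reagents that add atoms: none
Why: Oxoammonium (TEMPO/PhI(OAc)2) oxidation of the primary alcohol to the aldehyde under nearly neutral conditions, which should not epimerise the cis-epoxy aldehyde.

Step 7
Reactants: 9 (2S)-but-3-ene-1,2-diol
Product: 10 (4S)-4-ethenyl-2-(naphthalen-2-yl)-1,3-dioxolane (both epimers at the acetal carbon)
Conditions: 2-naphthaldehyde, p-TsOH·H2O (cat.), toluene, reflux (Dean–Stark)
Reagents that add atoms: 2-naphthaldehyde O=Cc1ccc2ccccc2c1
Why: Acid-catalysed acetalisation of the 1,2-diol (1,3-dioxolane formation) with azeotropic removal of water; C8 is untouched and the acetal epimers converge in step 8.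

Step 8
Reactants: 10 naphthylidene acetal
Product: 11 (2S)-2-(naphthalen-2-ylmethoxy)but-3-en-1-ol
Conditions: iBu2AlH (3 equiv), CH2Cl2, −78 to 0 °C; aq. potassium sodium tartrate (KNaC4H4O6)
Reagents that add atoms: none
Why: Regioselective reductive opening of the arylidene acetal: aluminium binds the less hindered primary oxygen and hydride reduces the oxocarbenium ion, leaving the naphthylmethyl ether on the secondary oxygen (C8).

Step 9
Reactants: 11 (2S)-2-(naphthalen-2-ylmethoxy)but-3-en-1-ol
Product: 12 (2S)-2-(naphthalen-2-ylmethoxy)but-3-enal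
Conditions: Dess–Martin periodinane, CH2Cl2, 0 °C; used crude at once
Reagents that add atoms: none
Why: Dess–Martin oxidation under neutral conditions at 0 °C, so that the α-alkoxy β,γ-unsaturated aldehyde is neither epimerised nor isomerised into conjugation.

Step 10
Reactants: 13 2-(trimethylsilyl)ethyl acetate
Product: 15 ketene silyl acetal tert-butyl(dimethyl)({1-[2-(trimethylsilyl)ethoxy]ethenyl}oxy)silane, via lithium enolate 14 (not isolated)
Conditions: LiN(iPr)2, THF, −78 °C; t-BuMe2SiCl, DMPU, −78 °C to rt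
Reagents that add atoms: tert-butyl(chloro)dimethylsilane CC(C)(C)[Si](C)(C)Cl
Why: Kinetic ester enolate formation and O-silylation give the ketene silyl acetal needed for the Mukaiyama aldol reaction.

Step 11
Reactants: 12 (2S)-2-(naphthalen-2-ylmethoxy)but-3-enal; 15 ketene silyl acetal
Product: 16 2-(trimethylsilyl)ethyl (3S,4S)-3-hydroxy-4-(naphthalen-2-ylmethoxy)hex-5-enoate
Conditions: MgBr2·OEt2 (3 equiv), CH2Cl2, −78 to −30 °C; aq. NH4Cl
Reagents that add atoms: none
Why: Chelation-controlled Mukaiyama aldol addition: MgBr2 binds the aldehyde oxygen and the C8 ether oxygen in a five-membered chelate and the ketene acetal attacks the face opposite the vinyl group, which should give the 8,9-syn adduct (9S).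

Step 12
Reactants: 16 β-hydroxy ester
Product: 17 2-(trimethylsilyl)ethyl (3S,4S)-4-(naphthalen-2-ylmethoxy)-3-(triethylsilyloxy)hex-5-enoate (fragment B)
Conditions: Et3SiCl, imidazole, DMF, 0 °C to rt
Reagents that add atoms: chlorotriethylsilane CC[Si](Cl)(CC)CC
Why: Imidazole-assisted silylation of the secondary alcohol masks C9–OH against the enolate chemistry; no stereocentre is touched.

Step 13
Reactants: 18 methyl (2Z)-2-methylbut-2-enoate (methyl angelate)
Product: 19 (2Z)-2-methylbut-2-en-1-ol
Conditions: iBu2AlH (2.2 equiv), CH2Cl2, −78 °C; aq. potassium sodium tartrate (KNaC4H4O6)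
Reagents that add atoms: none
Why: iBu2AlH reduces the ester to the allylic alcohol (1,2-reduction) without isomerising the Z (angelate) double bond.

Step 14
Reactants: 19 (2Z)-2-methylbut-2-en-1-ol
Product: 20 [(2S,3R)-2,3-dimethyloxiran-2-yl]methanol
Conditions: Ti(OiPr)4 (0.1 equiv), L-(+)-diethyl tartrate (0.12 equiv), t-BuOOH, 4 Å molecular sieves, CH2Cl2, −20 °C
Reagents that add atoms: tert-butyl hydroperoxide CC(C)(C)OO
Why: Katsuki–Sharpless asymmetric epoxidation with the L-tartrate ligand, which should make the quaternary carbinol-bearing carbon 2S; the Z geometry gives the cis-oxirane (3R).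

Step 15
Reactants: 20 [(2S,3R)-2,3-dimethyloxiran-2-yl]methanol
Product: 21 (2R,3R)-2,3-dimethyloxirane-2-carboxylic acid (fragment C)
Conditions: TEMPO (0.2 equiv), PhI(OAc)2 (2.2 equiv), MeCN/H2O (1:1), 0 °C to rt
Reagents that add atoms: water O
Why: TEMPO/PhI(OAc)2 oxidation in aqueous acetonitrile takes the primary alcohol through the aldehyde hydrate to the acid; the C2 descriptor changes to R only through the priority change and neither oxirane carbon is touched.

Step 16
Reactants: 17 fragment B ester; 8 fragment A aldehyde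
Product: 23 aldol adduct (epimers at C1 and C10), via lithium enolate 22 (not isolated)
Conditions: LiN(iPr)2 (1.1 equiv), THF, −78 °C; then 8, −78 °C; AcOH quench at −78 °C
Reagents that add atoms: none
Why: Aldol addition of the lithium ester enolate (C10) to the epoxy aldehyde (C1) at −78 °C, where β-elimination of silanolate is slow; the two new centres are mixtures, which does not matter because both become sp2 in step 17.

Step 17
Reactants: 23 aldol adduct
Product: 25 (1(10)E)-enoate with C7 vinyl group, via mesylate 24 (not isolated)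
Conditions: MsCl, Et3N, CH2Cl2, 0 °C; then DBU, 0 °C to rt
Reagents that add atoms: none
Why: Mesylation and E1cB elimination (aldol condensation): the enolate expels mesylate at C1 far more readily than the silyloxy group at C9, and the more stable enoate with C2 trans to the ester (C9 and C2 cis, as in ring A) should predominate.

Step 18
Reactants: 25 enoate with C7 vinyl group
Product: 27 C7 aldehyde, via diol 26 (not isolated)
Conditions: OsO4 (0.02 equiv), NaIO4 (4 equiv), 2,6-lutidine, dioxane/H2O (3:1), rt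
Reagents that add atoms: osmium tetroxide O=[Os](=O)(=O)=O; sodium periodate [Na+].[O-]I(=O)(=O)=O
Why: Lemieux–Johnson oxidative cleavage: OsO4 dihydroxylates the monosubstituted terminal alkene much faster than the electron-poor trisubstituted enoate and NaIO4 cleaves the diol to the C7 aldehyde, while the lutidine buffer should keep C8 from epimerising.

Step 19
Reactants: 27 C7 aldehyde; 28 methyl acrylate
Product: 29 Morita–Baylis–Hillman adduct (both C7 epimers)
Conditions: DABCO (1 equiv), methyl acrylate (excess, neat), rt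
Reagents that add atoms: none
Why: Morita–Baylis–Hillman reaction: DABCO adds to methyl acrylate and the ammonium enolate adds to the C7 aldehyde; both C7 carbinol epimers converge in step 20.

Step 20
Reactants: 29 Morita–Baylis–Hillman adduct
Product: 30 (Z)-allylic bromide (C13 bromide, C7=C11)
Conditions: NBS, Me2S, CH2Cl2, 0 °C (reagent preformed); then 29, 0 °C to rt
Reagents that add atoms: N-bromosuccinimide O=C1CCC(=O)N1Br
Why: Corey–Kim-type activation of the allylic alcohol as an alkoxysulfonium ion and SN2′ attack of bromide give the transposed primary allylic bromide with the thermodynamically preferred Z geometry (C8 cis to CH2Br).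

Step 21
Reactants: 30 (Z)-allylic bromide
Product: 31 C6 primary alcohol
Conditions: DDQ (1.1 equiv), CH2Cl2/pH 7 phosphate buffer (10:1), 0 °C
Reagents that add atoms: none
Why: Oxidative cleavage of the electron-rich 3,4-dimethoxybenzyl ether by DDQ (hydride abstraction, then hydrolysis of the oxocarbenium ion) at 0 °C, where the naphthylmethyl ether, the silyl ether and the allylic bromide should survive.

Step 22
Reactants: 31 C6 primary alcohol
Product: 32 seco-aldehyde (C6 aldehyde, C13 bromide)
Conditions: Dess–Martin periodinane, CH2Cl2, 0 °C to rt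
Reagents that add atoms: none
Why: Dess–Martin oxidation of the primary alcohol to the α,β-epoxy aldehyde under neutral conditions compatible with the allylic bromide.

Step 23
Reactants: 32 seco-aldehyde
Product: 34 bicyclic lactone (rings A and B; 6S,7R), via chromium alkoxide 33 (not isolated)
Conditions: CrCl2 (10 equiv), 4 Å molecular sieves, THF, 25 °C, 32 added over 12 h to 0.002 M; aq. NH4Cl
Reagents that add atoms: none
Why: Two equivalents of CrCl2 (divalent chromium, a one-electron donor) reduce the allylic C13–Br bond to a trivalent 2-(methoxycarbonyl)allylchromium species that attacks the C6 aldehyde through its γ-carbon C7 in a closed six-membered chair transition state, and the chromium alkoxide 33 then displaces methoxide from the C12 ester. The closest known reaction type is the intramolecular Nozaki–Hiyama–Kishi (chromium Barbier) allylation of ω-formyl 2-(bromomethyl)-2-enoates, α,β-epoxy aldehydes included, that closes ten-membered germacranolide rings together with their α-methylene lactones. Ring A closes by 10-exo-trig addition of C7 to the aldehyde carbon and ring B by 5-exo-trig acyl substitution of O6 at C12. The anti C6/C7 relationship (trans-fused lactone) should follow from the chair in which the equilibrating allylchromium places the ring bonds C6–C5 and C7–C8 equatorial; the face of the allyl unit is set by the C8 stereocentre (C8–H in the allyl plane to avoid allylic strain, attack anti to the C8–C9 bond, giving 7R), and the face of the aldehyde by the C5 oxirane, whose oxygen should sit syn to the carbonyl oxygen on the same chromium centre while C7 enters anti to the C4–C5 bond, giving 6S. The step needs ring closure to outrun oligomerisation, which the three cis units (C1=C10 and both oxiranes) and slow addition at high dilution should secure, and it needs chemoselectivity, which rests on the inertness of divalent chromium toward oxiranes, the enoate, the silyl ether and the arylmethyl ether.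

Step 24
Reactants: 34 bicyclic lactone
Product: 35 C8 alcohol
Conditions: DDQ (2.5 equiv), CH2Cl2/pH 7 phosphate buffer (10:1), rt
Reagents that add atoms: none
Why: DDQ cleavage of the 2-naphthylmethyl ether (same mechanism as step 21, now at room temperature with excess oxidant) frees C8–OH; no stereocentre is touched.

Step 25
Reactants: 35 C8 alcohol; 21 (2R,3R)-2,3-dimethyloxirane-2-carboxylic acid
Product: 37 C8 epoxyangelate, via mixed anhydride 36 (not isolated)
Conditions: 21, 2,4,6-trichlorobenzoyl chloride, Et3N, toluene, rt; then 35, DMAP, toluene, rt to 40 °C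
Reagents that add atoms: none
Why: Yamaguchi esterification: the mixed anhydride transfers the epoxy acyl group through the acylpyridinium ion to the hindered C8 hydroxyl; the acid has no α-hydrogen, so its two centres cannot epimerise.

Step 26
Reactants: 37 C8 epoxyangelate
Product: 38 C9 alcohol
Conditions: HF·pyridine, pyridine, THF, 0 °C
Reagents that add atoms: none
Why: Fluoride-mediated cleavage of the secondary triethylsilyl ether with pyridine-buffered HF·pyridine, conditions under which the 2-(trimethylsilyl)ethyl ester and, at 0 °C, the oxiranes should persist.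

Step 27
Reactants: 38 C9 alcohol
Product: 39 2-(trimethylsilyl)ethyl ester of the target
Conditions: Ac2O, pyridine, DMAP (cat.), CH2Cl2, 0 °C to rt
Reagents that add atoms: acetic anhydride CC(=O)OC(C)=O
Why: DMAP-catalysed acetylation of the C9 hydroxyl; the hindered quaternary acyl group on O8 is not expected to migrate.

Step 28
Reactants: 39 2-(trimethylsilyl)ethyl ester of the target
Product: 40 target
Conditions: tris(dimethylamino)sulfonium difluorotrimethylsilicate (TASF), DMF, 0 °C; cold dilute aq. HCl (pH 3) work-up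
Reagents that add atoms: none
Why: Fluoride attack on silicon triggers β-elimination of the 2-(trimethylsilyl)ethyl ester (fragmentation to Me3SiF, ethene and carboxylate) under non-hydrolytic conditions that should leave acetate, lactone, epoxy ester and oxiranes intact.

**Compound list**

1 | (2Z)-3-methylpent-2-en-4-yn-1-ol | C#C/C(C)=C\CO | starting material
2 | [(2R,3S)-3-ethynyl-3-methyloxiran-2-yl]methanol | C#C[C@]1(C)O[C@@H]1CO | intermediate
3 | (2S,3R)-3-{[(3,4-dimethoxybenzyl)oxy]methyl}-2-ethynyl-2-methyloxirane | C#C[C@]1(C)O[C@@H]1COCc1ccc(OC)c(OC)c1 | intermediate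
4 | lithium acetylide of 3 | [Li]C#C[C@]1(C)O[C@@H]1COCc1ccc(OC)c(OC)c1 | intermediate (not isolated)
5 | 3-[(2S,3R)-3-{[(3,4-dimethoxybenzyl)oxy]methyl}-2-methyloxiran-2-yl]prop-2-yn-1-ol | OCC#C[C@]1(C)O[C@@H]1COCc1ccc(OC)c(OC)c1 | intermediate
6 | (2Z)-3-[(2S,3R)-3-{[(3,4-dimethoxybenzyl)oxy]methyl}-2-methyloxiran-2-yl]prop-2-en-1-ol | OC/C=C\[C@]1(C)O[C@@H]1COCc1ccc(OC)c(OC)c1 | intermediate
7 | {(2R,3R)-3-[(2R,3R)-3-{[(3,4-dimethoxybenzyl)oxy]methyl}-2-methyloxiran-2-yl]oxiran-2-yl}methanol (germacrane 2R,3R,4R,5R) | OC[C@H]1O[C@H]1[C@]1(C)O[C@@H]1COCc1ccc(OC)c(OC)c1 | intermediate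
8 | (2S,3R)-3-[(2R,3R)-3-{[(3,4-dimethoxybenzyl)oxy]methyl}-2-methyloxiran-2-yl]oxirane-2-carbaldehyde (fragment A) | O=C[C@H]1O[C@H]1[C@]1(C)O[C@@H]1COCc1ccc(OC)c(OC)c1 | intermediate
9 | (2S)-but-3-ene-1,2-diol | C=C[C@H](O)CO | starting material
10 | (4S)-4-ethenyl-2-(naphthalen-2-yl)-1,3-dioxolane (both epimers at C2) | C=C[C@H]1COC(c2ccc3ccccc3c2)O1 | intermediate
11 | (2S)-2-(naphthalen-2-ylmethoxy)but-3-en-1-ol | C=C[C@H](OCc1ccc2ccccc2c1)CO | intermediate
12 | (2S)-2-(naphthalen-2-ylmethoxy)but-3-enal | C=C[C@H](OCc1ccc2ccccc2c1)C=O | intermediate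
13 | 2-(trimethylsilyl)ethyl acetate | CC(=O)OCC[Si](C)(C)C | starting material
14 | lithium enolate of 13 | [Li]OC(=C)OCC[Si](C)(C)C | intermediate (not isolated)
15 | tert-butyl(dimethyl)({1-[2-(trimethylsilyl)ethoxy]ethenyl}oxy)silane | C=C(OCC[Si](C)(C)C)O[Si](C)(C)C(C)(C)C | intermediate
16 | 2-(trimethylsilyl)ethyl (3S,4S)-3-hydroxy-4-(naphthalen-2-ylmethoxy)hex-5-enoate | C=C[C@H](OCc1ccc2ccccc2c1)[C@@H](O)CC(=O)OCC[Si](C)(C)C | intermediate
17 | 2-(trimethylsilyl)ethyl (3S,4S)-4-(naphthalen-2-ylmethoxy)-3-(triethylsilyloxy)hex-5-enoate (fragment B) | C=C[C@H](OCc1ccc2ccccc2c1)[C@@H](O[Si](CC)(CC)CC)CC(=O)OCC[Si](C)(C)C | intermediate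
18 | methyl (2Z)-2-methylbut-2-enoate (methyl angelate) | C/C=C(/C)C(=O)OC | starting material
19 | (2Z)-2-methylbut-2-en-1-ol | C/C=C(/C)CO | intermediate
20 | [(2S,3R)-2,3-dimethyloxiran-2-yl]methanol | OC[C@]1(C)O[C@@H]1C | intermediate
21 | (2R,3R)-2,3-dimethyloxirane-2-carboxylic acid (fragment C) | OC(=O)[C@]1(C)O[C@@H]1C | intermediate
22 | lithium enolate of 17 | C=C[C@H](OCc1ccc2ccccc2c1)[C@@H](O[Si](CC)(CC)CC)C=C(O[Li])OCC[Si](C)(C)C | intermediate (not isolated)
23 | aldol adduct: 2-(trimethylsilyl)ethyl (3S,4S)-2-{hydroxy[(2R,3R)-3-((2R,3R)-3-{[(3,4-dimethoxybenzyl)oxy]methyl}-2-methyloxiran-2-yl)oxiran-2-yl]methyl}-4-(naphthalen-2-ylmethoxy)-3-(triethylsilyloxy)hex-5-enoate (epimers at C1 and C10) | C=C[C@H](OCc1ccc2ccccc2c1)[C@@H](O[Si](CC)(CC)CC)C(C(=O)OCC[Si](C)(C)C)C(O)[C@H]1O[C@H]1[C@]1(C)O[C@@H]1COCc1ccc(OC)c(OC)c1 | intermediate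
24 | C1 methanesulfonate of 23 | C=C[C@H](OCc1ccc2ccccc2c1)[C@@H](O[Si](CC)(CC)CC)C(C(=O)OCC[Si](C)(C)C)C(OS(C)(=O)=O)[C@H]1O[C@H]1[C@]1(C)O[C@@H]1COCc1ccc(OC)c(OC)c1 | intermediate (not isolated)
25 | 2-(trimethylsilyl)ethyl (2E,3S,4S)-2-{[(2R,3R)-3-((2R,3R)-3-{[(3,4-dimethoxybenzyl)oxy]methyl}-2-methyloxiran-2-yl)oxiran-2-yl]methylidene}-4-(naphthalen-2-ylmethoxy)-3-(triethylsilyloxy)hex-5-enoate | C=C[C@H](OCc1ccc2ccccc2c1)[C@@H](O[Si](CC)(CC)CC)/C(C(=O)OCC[Si](C)(C)C)=C\[C@H]1O[C@H]1[C@]1(C)O[C@@H]1COCc1ccc(OC)c(OC)c1 | intermediate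
26 | 5,6-dihydroxyhexanoate from 25 (vinyl group dihydroxylated, both epimers at the new carbinol; all other centres as in 25) | OCC(O)[C@H](OCc1ccc2ccccc2c1)[C@@H](O[Si](CC)(CC)CC)/C(C(=O)OCC[Si](C)(C)C)=C\[C@H]1O[C@H]1[C@]1(C)O[C@@H]1COCc1ccc(OC)c(OC)c1 | intermediate (not isolated)
27 | 2-(trimethylsilyl)ethyl (2E,3S,4R)-2-{[(2R,3R)-3-((2R,3R)-3-{[(3,4-dimethoxybenzyl)oxy]methyl}-2-methyloxiran-2-yl)oxiran-2-yl]methylidene}-4-(naphthalen-2-ylmethoxy)-5-oxo-3-(triethylsilyloxy)pentanoate (C7 aldehyde; C8 geometry as in 25) | O=C[C@H](OCc1ccc2ccccc2c1)[C@@H](O[Si](CC)(CC)CC)/C(C(=O)OCC[Si](C)(C)C)=C\[C@H]1O[C@H]1[C@]1(C)O[C@@H]1COCc1ccc(OC)c(OC)c1 | intermediate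
28 | methyl acrylate | C=CC(=O)OC | starting material
29 | Morita–Baylis–Hillman adduct: 1-methyl 7-[2-(trimethylsilyl)ethyl] (6E)-6-{[bis-oxiranyl]methylidene}-3-hydroxy-2-methylidene-4-(naphthalen-2-ylmethoxy)-5-(triethylsilyloxy)heptanedioate (both C7 epimers; C8, C9 and oxiranes as in 25) | C=C(C(=O)OC)C(O)[C@H](OCc1ccc2ccccc2c1)[C@@H](O[Si](CC)(CC)CC)/C(C(=O)OCC[Si](C)(C)C)=C\[C@H]1O[C@H]1[C@]1(C)O[C@@H]1COCc1ccc(OC)c(OC)c1 | intermediate
30 | 1-methyl 7-[2-(trimethylsilyl)ethyl] (2Z,4S,5S,6E)-2-(bromomethyl)-6-{[(2R,3R)-3-((2R,3R)-3-{[(3,4-dimethoxybenzyl)oxy]methyl}-2-methyloxiran-2-yl)oxiran-2-yl]methylidene}-4-(naphthalen-2-ylmethoxy)-5-(triethylsilyloxy)hept-2-enedioate | BrC/C(C(=O)OC)=C\[C@H](OCc1ccc2ccccc2c1)[C@@H](O[Si](CC)(CC)CC)/C(C(=O)OCC[Si](C)(C)C)=C\[C@H]1O[C@H]1[C@]1(C)O[C@@H]1COCc1ccc(OC)c(OC)c1 | intermediate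
31 | C6 alcohol: as 30 with the (2R,3R)-3-(hydroxymethyl)-2-methyloxiran-2-yl group in place of the dimethoxybenzyl ether | BrC/C(C(=O)OC)=C\[C@H](OCc1ccc2ccccc2c1)[C@@H](O[Si](CC)(CC)CC)/C(C(=O)OCC[Si](C)(C)C)=C\[C@H]1O[C@H]1[C@]1(C)O[C@@H]1CO | intermediate
32 | seco-aldehyde: as 30 with a (2S,3S)-3-formyl-2-methyloxiran-2-yl group (C6 aldehyde; geometry at C4 and C5 unchanged) | BrC/C(C(=O)OC)=C\[C@H](OCc1ccc2ccccc2c1)[C@@H](O[Si](CC)(CC)CC)/C(C(=O)OCC[Si](C)(C)C)=C\[C@H]1O[C@H]1[C@]1(C)O[C@@H]1C=O | intermediate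
33 | dichlorochromium (trivalent chromium) alkoxide of the ring A hydroxy ester (C6–O–CrCl2; C7 carries the methyl propenoate unit; geometry at C6 and C7 as in 34) | C=C(C(=O)OC)[C@@H]1[C@H](OCc2ccc3ccccc3c2)[C@@H](O[Si](CC)(CC)CC)/C(C(=O)OCC[Si](C)(C)C)=C\[C@H]2O[C@H]2[C@]2(C)O[C@@H]2[C@H]1O[Cr](Cl)Cl | intermediate (not isolated)
34 | 2-(trimethylsilyl)ethyl (1(10)E,2R,3R,4R,5R,6S,7R,8S,9S)-2,3:4,5-diepoxy-8-(naphthalen-2-ylmethoxy)-9-(triethylsilyloxy)germacra-1(10),11(13)-dien-12,6-olid-14-oate | C=C1C(=O)O[C@H]2[C@H]1[C@H](OCc1ccc3ccccc3c1)[C@@H](O[Si](CC)(CC)CC)/C(C(=O)OCC[Si](C)(C)C)=C\[C@H]1O[C@H]1[C@]1(C)O[C@H]21 | intermediate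
35 | 8-hydroxy analogue of 34 (naphthylmethyl removed) | C=C1C(=O)O[C@H]2[C@H]1[C@H](O)[C@@H](O[Si](CC)(CC)CC)/C(C(=O)OCC[Si](C)(C)C)=C\[C@H]1O[C@H]1[C@]1(C)O[C@H]21 | intermediate
36 | mixed anhydride of 21 and 2,4,6-trichlorobenzoic acid | O=C(OC(=O)c1c(Cl)cc(Cl)cc1Cl)[C@]1(C)O[C@@H]1C | intermediate (not isolated)
37 | 8-O-[(2R,3R)-2,3-dimethyloxirane-2-carbonyl] 9-O-triethylsilyl 2-(trimethylsilyl)ethyl ester | C=C1C(=O)O[C@H]2[C@H]1[C@H](OC(=O)[C@]1(C)O[C@@H]1C)[C@@H](O[Si](CC)(CC)CC)/C(C(=O)OCC[Si](C)(C)C)=C\[C@H]1O[C@H]1[C@]1(C)O[C@H]21 | intermediate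
38 | 9-hydroxy analogue of 37 | C=C1C(=O)O[C@H]2[C@H]1[C@H](OC(=O)[C@]1(C)O[C@@H]1C)[C@@H](O)/C(C(=O)OCC[Si](C)(C)C)=C\[C@H]1O[C@H]1[C@]1(C)O[C@H]21 | intermediate
39 | 2-(trimethylsilyl)ethyl ester of the target | C=C1C(=O)O[C@H]2[C@H]1[C@H](OC(=O)[C@]1(C)O[C@@H]1C)[C@@H](OC(C)=O)/C(C(=O)OCC[Si](C)(C)C)=C\[C@H]1O[C@H]1[C@]1(C)O[C@H]21 | intermediate
40 | target | C=C1C(=O)O[C@H]2[C@H]1[C@H](OC(=O)[C@]1(C)O[C@@H]1C)[C@@H](OC(C)=O)/C(C(=O)O)=C\[C@H]1O[C@H]1[C@]1(C)O[C@H]21 | target

**Step count and risks**

Total step count: 28. Longest linear sequence: 19 steps (steps 1–6 and 16–28, from 1 to 40).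

Steps most likely to fail:

1. Step 23 (key ring closure). The face of the epoxy aldehyde may not be differentiated well enough in the closed transition state: attack through the non-chelated, Felkin-type arrangement would give C6 epimers, and intermolecular coupling can compete with ring closure. Fallback, from 32 back to 34: C6 is no longer set in the carbon–carbon bond formation. Compound 32 is cyclised with catalytic CrCl2, Mn powder and Me3SiCl in THF, so that the alkoxide is trapped and cannot lactonise, giving the C6 trimethylsilyl ether F1 (both C6 epimers, C7 as in 34). Buffered HF·pyridine liberates the ring A hydroxy ester F2, which is oxidised at once with Dess–Martin periodinane to the C6 ketone F3. A Corey–Bakshi–Shibata reduction with the oxazaborolidine enantiomer matched to the 6S carbinol returns the 6S epimer of F2, which closes to lactone 34.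

2. Step 5 (second epoxidation). Oxygen transfer to a cis-allylic alcohol whose cis substituent is a fully substituted oxiranyl carbon may be slow and mismatched with the existing oxirane, and opening of the vinyl oxirane by the titanium alkoxide can overtake it. Fallback, from 1 back to 7: the order of the two oxiranes is reversed and the second is made without a directing hydroxyl. Compound 1 is etherified first (NaH, 3,4-dimethoxybenzyl bromide) to the dimethoxybenzyl ether F4. Its lithium acetylide F5 (n-BuLi) is hydroxymethylated with paraformaldehyde to the propargylic alcohol F6, and Lindlar reduction gives the (2Z,4Z)-dienol F7. Sharpless epoxidation (D-(−)-diethyl tartrate) of this unhindered cis-allylic alcohol gives the 2,3-epoxy alcohol F8. Shi epoxidation (D-fructose-derived ketone, KHSO5, pH 10.5 buffer, 0 °C) of the remaining trisubstituted C4=C5 alkene then gives 7.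

3. Step 19 (Morita–Baylis–Hillman reaction). The amine-catalysed addition is slow on this α-alkoxy β-silyloxy aldehyde, so β-elimination of silanol and epimerisation at C8 can overtake it. Fallback, from 27 back to 29: the acrylate α-carbanion is supplied as a preformed organometallic instead of by amine catalysis. Hydroalumination of methyl propiolate (iBu2AlH, N-methylmorpholine N-oxide, THF, 0 °C) gives the vinylalane [1-(methoxycarbonyl)ethenyl]bis(2-methylpropyl)aluminium F9, which should add to 27 at −78 to 0 °C to give 29 directly.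

Further compounds
F1 | step 23 | ring A hydroxy ester as its C6 trimethylsilyl ether (both C6 epimers; other centres as in 34) | C=C(C(=O)OC)[C@@H]1[C@H](OCc2ccc3ccccc3c2)[C@@H](O[Si](CC)(CC)CC)/C(C(=O)OCC[Si](C)(C)C)=C\[C@H]2O[C@H]2[C@]2(C)O[C@@H]2C1O[Si](C)(C)C
F2 | step 23 | ring A hydroxy ester (C6 carbinol, both epimers; C7 carries the methyl propenoate unit) | C=C(C(=O)OC)[C@@H]1[C@H](OCc2ccc3ccccc3c2)[C@@H](O[Si](CC)(CC)CC)/C(C(=O)OCC[Si](C)(C)C)=C\[C@H]2O[C@H]2[C@]2(C)O[C@@H]2C1O
F3 | step 23 | ring A C6 ketone | C=C(C(=O)OC)[C@@H]1[C@H](OCc2ccc3ccccc3c2)[C@@H](O[Si](CC)(CC)CC)/C(C(=O)OCC[Si](C)(C)C)=C\[C@H]2O[C@H]2[C@]2(C)O[C@@H]2C1=O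
F4 | step 5 | 4-({[(2Z)-3-methylpent-2-en-4-yn-1-yl]oxy}methyl)-1,2-dimethoxybenzene | C#C/C(C)=C\COCc1ccc(OC)c(OC)c1
F5 | step 5 | lithium acetylide of F4 | [Li]C#C/C(C)=C\COCc1ccc(OC)c(OC)c1
F6 | step 5 | (4Z)-6-[(3,4-dimethoxybenzyl)oxy]-4-methylhex-4-en-2-yn-1-ol | OCC#C/C(C)=C\COCc1ccc(OC)c(OC)c1
F7 | step 5 | (2Z,4Z)-6-[(3,4-dimethoxybenzyl)oxy]-4-methylhexa-2,4-dien-1-ol | OC/C=C\C(C)=C/COCc1ccc(OC)c(OC)c1
F8 | step 5 | [(2R,3S)-3-{(2Z)-4-[(3,4-dimethoxybenzyl)oxy]but-2-en-2-yl}oxiran-2-yl]methanol | OC[C@H]1O[C@H]1/C(C)=C\COCc1ccc(OC)c(OC)c1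
F9 | step 19 | [1-(methoxycarbonyl)ethenyl]bis(2-methylpropyl)aluminium | C=C(C(=O)OC)[Al](CC(C)C)CC(C)C
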